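**Retrosynthetic overview**
- Target ⇐ selective thiolate mono-O-demethylation plus O-debenzylation of a symmetric 3,5-dimethoxy ring A that already carries the 4-(4-benzyloxybenzyl) group.
- Diarylmethane bond ⇐ directed ortho-lithiation of a 3,5-dimethoxybibenzyl at C4 (between the two OMe groups) and alkylation with 4-(benzyloxy)benzyl chloride.
- Bibenzyl CH2–CH2 ⇐ stilbene ⇐ key step: two aldehyde carbons are joined, 2-(benzyloxy)benzaldehyde as its N–H hydrazone (a benzyl carbanion equivalent) and 3,5-dimethoxybenzaldehyde, under Ru catalysis with loss of N2.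
- No ring is constructed: all three benzene rings are bought. Ring B is joined to ring A first, then ring C is attached to ring A.

Assumption: the target has no stereocentre or other stereogenic element, so it is one achiral compound and no enantiocontrol is needed.

**Step 1**
Reactants: 1 2-(benzyloxy)benzaldehyde; 2 hydrazine (used as the monohydrate); 3 3,5-dimethoxybenzaldehyde
Product: 5 (E)-1-(benzyloxy)-2-[2-(3,5-dimethoxyphenyl)ethenyl]benzene, via (E)-[2-(benzyloxy)benzylidene]hydrazine 4 (not isolated)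
Conditions: 1 + N2H4·H2O, THF, rt, 1 h; then 3, [Ru(p-cymene)Cl2]2 (1.5 mol%), dmpe (3 mol%), t-BuOK (50 mol%), THF, 45 → 80 °C
Reagents that add atoms: none
Why: Ru(II)-catalysed hydrazone-umpolung carbonyl–carbonyl olefination, in which hydrazone 4 acts as a benzyl carbanion equivalent, adds to aldehyde 3 through a six-membered Ru transition state and then loses N2 and hydroxide (Wolff–Kishner-type/E1cB), so two natively electrophilic carbonyl carbons are joined; the alkene geometry (E major) does not matter because step 2 removes it.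

**Step 2**
Reactants: 5 (E)-1-(benzyloxy)-2-[2-(3,5-dimethoxyphenyl)ethenyl]benzene
Product: 6 2-[2-(3,5-dimethoxyphenyl)ethyl]phenol
Conditions: H2 (1 atm), 10% Pd/C, EtOAc–EtOH, rt
Reagents that add atoms: none
Why: Heterogeneous catalytic hydrogenation saturates the stilbene C=C of either geometry and hydrogenolyses the aryl benzyl ether in the same operation, while the aryl methyl ethers are inert.

**Step 3**
Reactants: 6 2-[2-(3,5-dimethoxyphenyl)ethyl]phenol; 7 4-(benzyloxy)benzyl chloride
Product: 9 2-[2-(4-{[4-(benzyloxy)phenyl]methyl}-3,5-dimethoxyphenyl)ethyl]phenol, via lithium 2-[2-(4-lithio-3,5-dimethoxyphenyl)ethyl]phenolate 8 (not isolated)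
Conditions: n-BuLi (2.2 equiv), TMEDA, THF, 0 °C → rt; CuI (10 mol%), then 7, −78 °C → rt; aq. HCl work-up
Reagents that add atoms: none
Why: Directed ortho-metalation, in which the first equivalent of base makes the phenoxide and the second removes the ring-A proton flanked by two methoxy groups (kinetically far more acidic than any site next to O–Li or on the ethylene bridge), followed by copper-assisted SN2 benzylation of the aryl anion, with the lithium phenoxide too poor a nucleophile in THF to O-alkylate.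

**Step 4**
Reactants: 9 2-[2-(4-{[4-(benzyloxy)phenyl]methyl}-3,5-dimethoxyphenyl)ethyl]phenol
Product: 10 2-[(4-hydroxyphenyl)methyl]-5-[2-(2-hydroxyphenyl)ethyl]-3-methoxyphenol (CNP0353999.0)
Conditions: EtSNa (5 equiv), DMF, 140 °C; aq. HCl work-up
Reagents that add atoms: none
Why: Thiolate SN2 ether cleavage removes the O-benzyl group and one of the two symmetry-equivalent ring-A methyl groups, and the ring-A phenoxide formed then electronically blocks attack on the remaining methoxy group (selective mono-O-demethylation of a resorcinol dimethyl ether).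

**Compound list**
1 | 2-(benzyloxy)benzaldehyde | O=Cc1ccccc1OCc1ccccc1 | starting material
2 | hydrazine (as monohydrate) | NN | starting material
3 | 3,5-dimethoxybenzaldehyde | COc1cc(C=O)cc(OC)c1 | starting material
4 | (E)-[2-(benzyloxy)benzylidene]hydrazine | N/N=C/c1ccccc1OCc1ccccc1 | intermediate (not isolated)
5 | (E)-1-(benzyloxy)-2-[2-(3,5-dimethoxyphenyl)ethenyl]benzene | COc1cc(/C=C/c2ccccc2OCc2ccccc2)cc(OC)c1 | intermediate
6 | 2-[2-(3,5-dimethoxyphenyl)ethyl]phenol | COc1cc(CCc2ccccc2O)cc(OC)c1 | intermediate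
7 | 4-(benzyloxy)benzyl chloride | ClCc1ccc(OCc2ccccc2)cc1 | starting material
8 | lithium 2-[2-(4-lithio-3,5-dimethoxyphenyl)ethyl]phenolate | [Li]c1c(OC)cc(CCc2ccccc2O[Li])cc1OC | intermediate (not isolated)
9 | 2-[2-(4-{[4-(benzyloxy)phenyl]methyl}-3,5-dimethoxyphenyl)ethyl]phenol | COc1cc(CCc2ccccc2O)cc(OC)c1Cc1ccc(OCc2ccccc2)cc1 | intermediate
10 | 2-[(4-hydroxyphenyl)methyl]-5-[2-(2-hydroxyphenyl)ethyl]-3-methoxyphenol | COc1cc(CCc2ccccc2O)cc(O)c1Cc1ccc(O)cc1 | target

**Total step count:** 4
**Longest linear sequence:** 4 steps (1 → 5 → 6 → 9 → 10)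

**Steps most likely to fail, with fallbacks**

Step 1 (Ru hydrazone olefination; azine formation between 4 and 3 or low conversion are the main threats). The fallback sets out from 1 and comes back at 6. Aldehyde 1 is condensed with propane-1,3-dithiol (BF3·OEt2, CH2Cl2) to give 2-[2-(benzyloxy)phenyl]-1,3-dithiane F1. n-BuLi in THF at −30 °C converts this into 2-[2-(benzyloxy)phenyl]-2-lithio-1,3-dithiane F2. Alkylation with commercial 3,5-dimethoxybenzyl bromide gives 2-[2-(benzyloxy)phenyl]-2-[(3,5-dimethoxyphenyl)methyl]-1,3-dithiane F3. Raney nickel in refluxing ethanol removes the sulfur to give 1-(benzyloxy)-2-[2-(3,5-dimethoxyphenyl)ethyl]benzene F4, and H2/Pd-C as in step 2 cleaves the benzyl ether to give 6.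

Step 3 (lithiation in the presence of the phenoxide, and benzylation of the aryl anion by a benzylic chloride). The fallback sets out from 6 and comes back at 9. The dianion 8 is made in the same way but is trapped with 4-(benzyloxy)benzaldehyde instead of 7, with a water quench. This carbonyl addition gives racemic 2-[2-(4-{[4-(benzyloxy)phenyl](hydroxy)methyl}-3,5-dimethoxyphenyl)ethyl]phenol F5. Ionic hydrogenation of this doubly benzylic, strongly cation-stabilised carbinol (Et3SiH, TFA, CH2Cl2, 0 °C) gives 9.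

Step 4 (incomplete or excessive demethylation). The fallback sets out from 4 and comes back at 10, with the two ring-A oxygens differentiated from the start.
- Commercial 3-hydroxy-5-methoxybenzaldehyde is protected (MOMCl, K2CO3, acetone) to give 3-methoxy-5-(methoxymethoxy)benzaldehyde F6.
- F6 replaces 3 in the Ru coupling with hydrazone 4, giving (E)-1-(benzyloxy)-2-{2-[3-methoxy-5-(methoxymethoxy)phenyl]ethenyl}benzene F7.
- H2/Pd-C gives 2-{2-[3-methoxy-5-(methoxymethoxy)phenyl]ethyl}phenol F8.
- n-BuLi (2.2 equiv)/TMEDA lithiates between OMe and OMOM to give lithium 2-{2-[4-lithio-3-methoxy-5-(methoxymethoxy)phenyl]ethyl}phenolate F9.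
- CuI-assisted benzylation with 7 gives 2-[2-(4-{[4-(benzyloxy)phenyl]methyl}-3-methoxy-5-(methoxymethoxy)phenyl)ethyl]phenol F10.
- H2, Pd/C in MeOH containing HCl removes the benzyl and MOM groups to give 10.

**Further compounds**
F1 | step 1 | 2-[2-(benzyloxy)phenyl]-1,3-dithiane | C1CSC(SC1)c1ccccc1OCc1ccccc1
F2 | step 1 | 2-[2-(benzyloxy)phenyl]-2-lithio-1,3-dithiane | [Li]C1(SCCCS1)c1ccccc1OCc1ccccc1
F3 | step 1 | 2-[2-(benzyloxy)phenyl]-2-[(3,5-dimethoxyphenyl)methyl]-1,3-dithiane | COc1cc(CC2(SCCCS2)c2ccccc2OCc2ccccc2)cc(OC)c1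
F4 | step 1 | 1-(benzyloxy)-2-[2-(3,5-dimethoxyphenyl)ethyl]benzene | COc1cc(CCc2ccccc2OCc2ccccc2)cc(OC)c1
F5 | step 3 | 2-[2-(4-{[4-(benzyloxy)phenyl](hydroxy)methyl}-3,5-dimethoxyphenyl)ethyl]phenol (racemic) | COc1cc(CCc2ccccc2O)cc(OC)c1C(O)c1ccc(OCc2ccccc2)cc1
F6 | step 4 | 3-methoxy-5-(methoxymethoxy)benzaldehyde | COCOc1cc(C=O)cc(OC)c1
F7 | step 4 | (E)-1-(benzyloxy)-2-{2-[3-methoxy-5-(methoxymethoxy)phenyl]ethenyl}benzene | COCOc1cc(/C=C/c2ccccc2OCc2ccccc2)cc(OC)c1
F8 | step 4 | 2-{2-[3-methoxy-5-(methoxymethoxy)phenyl]ethyl}phenol | COCOc1cc(CCc2ccccc2O)cc(OC)c1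
F9 | step 4 | lithium 2-{2-[4-lithio-3-methoxy-5-(methoxymethoxy)phenyl]ethyl}phenolate | [Li]c1c(OC)cc(CCc2ccccc2O[Li])cc1OCOC
F10 | step 4 | 2-[2-(4-{[4-(benzyloxy)phenyl]methyl}-3-methoxy-5-(methoxymethoxy)phenyl)ethyl]phenol | COCOc1cc(CCc2ccccc2O)cc(OC)c1Cc1ccc(OCc2ccccc2)cc1
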